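## Retrosynthetic overview

- **Feature:** in ring B (ether carbon C1′, hydroxyl carbon C2′, bromines on C3′ and C5′), the O–C1′–C2′–OH array is the O–CH–C(=O) array of a 2-aryloxycyclohexanone two oxidation levels up. Its bromines lie ortho and para to the C2′ hydroxyl, where a free phenol brominates by itself.
- **Disconnection 1:** the ring A hydroxyl travels as a methyl ether and is freed last with BBr3.
- **Disconnection 2 (key):** ring B is traced back to a saturated cyclohexanone ring. Br2 acts first as the dehydrogenating agent and then as the source of both ring B bromines.
- **Disconnection 3:** the ether bond is made at an sp3 carbon by SN2 of a phenoxide on 2-chlorocyclohexanone. Ring A has its bromines ortho and para to the ether oxygen, so they go onto guaiacol while that oxygen is still a free OH.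
- **Ring order:** ring A is bought as an arene. The six-membered carbocycle is bought as cyclohexanone, attached, and only then turned into ring B. No ring is closed anywhere.

Key step: step 5

Remark: the target has no stereocentre. Every sp3 stereocentre met in steps 3 to 5 is racemic or a diastereomer mixture and is erased in step 5.

## Route

Step 1
Reactants: 1 guaiacol (2-methoxyphenol)
Product: 2 4-bromo-2-methoxyphenol
Conditions: NBS (1.0 equiv), MeCN, 0 °C to rt
Reagents that add atoms: N-bromosuccinimide, O=C1CCC(=O)N1Br
Why: Electrophilic aromatic bromination in which the free OH, the stronger of the two donors, should send the first bromine to its unhindered para carbon, as is usual for guaiacol with NBS in a polar solvent.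

Step 2
Reactants: 2 4-bromo-2-methoxyphenol
Product: 3 2,4-dibromo-6-methoxyphenol
Conditions: NBS (1.05 equiv), i-Pr2NH (10 mol %), CH2Cl2, 0 °C to rt
Reagents that add atoms: N-bromosuccinimide, O=C1CCC(=O)N1Br
Why: Amine-catalysed ortho-bromination of a phenol, in which the N-bromoamine formed in situ is hydrogen-bonded to the OH and should hand its bromine to the one free ortho carbon (C6) rather than to C5, the carbon para to the methoxy group.

Step 3
Reactants: 4 cyclohexanone
Product: 5 2-chlorocyclohexan-1-one (racemic)
Conditions: SO2Cl2 (1.0 equiv), CH2Cl2, 0 °C to rt; distillation
Reagents that add atoms: sulfuryl chloride, O=S(=O)(Cl)Cl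
Why: α-Chlorination of a ketone through its enol, a standard preparation in which one equivalent of reagent and distillation hold the product at the monochloride, whose α-stereocentre forms racemic.

Step 4
Reactants: 3 2,4-dibromo-6-methoxyphenol; 5 2-chlorocyclohexan-1-one (1.3 equiv)
Product: 7 2-(2,4-dibromo-6-methoxyphenoxy)cyclohexan-1-one (racemic), via 2-iodocyclohexanone 6 (not isolated)
Conditions: K2CO3 (1.5 equiv), KI (10 mol %), DMF, 60 °C
Reagents that add atoms: none
Why: Williamson-type SN2 O-alkylation of a phenoxide with an α-halo ketone, the standard entry to 2-aryloxycyclohexanones, helped by Finkelstein exchange to the iodide and by the low basicity of the dibromophenoxide, which disfavours enolate formation and Favorskii rearrangement; the new stereocentre forms racemic and is of no consequence.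

Step 5
Reactants: 7 2-(2,4-dibromo-6-methoxyphenoxy)cyclohexan-1-one
Product: 10 2,4-dibromo-6-(2,4-dibromo-6-methoxyphenoxy)phenol, via 2,6-dibromo ketone 8 (not isolated), via 2-aryloxyphenol 9 (not isolated)
Conditions: Br2 (2.1 equiv, dropwise), cat. HBr, glacial AcOH, rt, then 80 °C with N2 sweep; cool to 15 °C, Br2 (2.1 equiv), same pot
Reagents that add atoms: bromine, BrBr
Why: HBr-catalysed enolization toward both α-carbons and bromination should place one bromine on each of them (8); on warming, the tertiary bromide on the ether-bearing carbon ionizes to an oxygen-stabilized cation and loses a proton, the secondary bromide leaves from the derived dienol through a cyclohexadienyl cation, and the ring, now two oxidation levels higher, tautomerizes to phenol 9, which the second charge of bromine substitutes first para and then ortho to the new OH. The closest known chemistry is the halogenation–dehydrohalogenation aromatization of cyclohexanones and cyclohexenones to phenols and bromophenols, joined here to the ordinary electrophilic dibromination of a 2-aryloxyphenol; the type is established, this substrate is untested. No ring is closed: the carbocycle attached in step 4 gains three ring C=C bonds and becomes ring B, its carbonyl oxygen becomes the C2′ hydroxyl, and two C–Br bonds form at C3′ and C5′. No lasting stereocentre is created, and the stereocentres of 7 and 8 are erased. The step needs bromine to stay only ortho and para to the new OH: that OH is by far the strongest director, its other ortho carbon is blocked by the aryloxy group (a weak donor because its aryl ring is electron-poor), a bromine that survives aromatization on the α′ or γ carbon already sits at a wanted position, and dosing the bromine in two portions keeps free Br2 low while the transient enol-ether C=C, the one site that could fix a bromine meta to the OH, is present. Ring A should be spared because it has no free OH, is deactivated by two bromines and has both carbons ortho to the ether oxygen occupied, which also shuts off acid-induced cyclodehydration to a tetrahydrodibenzofuran, and the limit of 80 °C with removal of HBr protects the methyl ether.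

Step 6
Reactants: 10 2,4-dibromo-6-(2,4-dibromo-6-methoxyphenoxy)phenol
Product: 11 3,5-dibromo-2-(3,5-dibromo-2-hydroxyphenoxy)phenol (target, CNP0144684.0)
Conditions: BBr3 (3 equiv), CH2Cl2, −78 °C to rt; then H2O
Reagents that add atoms: none
Why: BBr3 demethylation of an aryl methyl ether (coordination of boron to the ether oxygen, then SN2 attack of bromide on the methyl carbon, then hydrolysis of the aryl borate), which should leave the diaryl ether and the four aryl bromides untouched.

## Compound list

1 | guaiacol (2-methoxyphenol) | COc1ccccc1O | starting material
2 | 4-bromo-2-methoxyphenol | COc1cc(Br)ccc1O | intermediate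
3 | 2,4-dibromo-6-methoxyphenol | COc1cc(Br)cc(Br)c1O | intermediate
4 | cyclohexanone | O=C1CCCCC1 | starting material
5 | 2-chlorocyclohexan-1-one (racemic) | O=C1CCCCC1Cl | intermediate
6 | 2-iodocyclohexan-1-one (racemic, not isolated) | O=C1CCCCC1I | intermediate
7 | 2-(2,4-dibromo-6-methoxyphenoxy)cyclohexan-1-one (racemic) | COc1cc(Br)cc(Br)c1OC1CCCCC1=O | intermediate
8 | 2,6-dibromo-2-(2,4-dibromo-6-methoxyphenoxy)cyclohexan-1-one (diastereomer mixture, not isolated) | COc1cc(Br)cc(Br)c1OC1(Br)CCCC(Br)C1=O | intermediate
9 | 2-(2,4-dibromo-6-methoxyphenoxy)phenol (not isolated) | COc1cc(Br)cc(Br)c1Oc1ccccc1O | intermediate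
10 | 2,4-dibromo-6-(2,4-dibromo-6-methoxyphenoxy)phenol | COc1cc(Br)cc(Br)c1Oc1cc(Br)cc(Br)c1O | intermediate
11 | 3,5-dibromo-2-(3,5-dibromo-2-hydroxyphenoxy)phenol | Oc1cc(Br)cc(Br)c1Oc1cc(Br)cc(Br)c1O | target

## Step count and risks

Total step count: 6. Longest linear sequence: 5 (steps 1, 2, 4, 5, 6).

**Step 5 (highest risk).**
- What may go wrong:
  - addition of bromine across the transient enol-ether double bond, fixing a bromine meta to the hydroxyl;
  - loss of the aryloxy group by solvolysis or bromide attack at the ether-bearing carbon before the ring is aromatic;
  - stalling of the dehydrobromination;
  - bromination of ring A by surplus reagent.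
- Fallback: oxidation and substitution are uncoupled. Setting out from 7, the ring is dehydrogenated without free bromine by CuBr2 (4.4 equiv) and LiBr in refluxing MeCN. Divalent copper brominates only through the enol, bromide assists loss of HBr, and the solvent is not nucleophilic; this is the known method for turning cyclohexenones into phenols. 2-(2,4-Dibromo-6-methoxyphenoxy)phenol 9 is then isolated and purified, and treated with Br2 (2.0 equiv) in AcOH at rt, which comes back to the route at 10. No compound outside the list is made (F0).

**Step 4.**
- What may go wrong: sluggish substitution by a weakly nucleophilic phenoxide flanked by two ortho substituents. It could be overtaken by enolization of the chloro ketone, leading to Favorskii-type ring contraction, self-condensation or loss of HCl.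
- Fallback: the C–O bond is made on an electrophile without acidic hydrogens, and the carbonyl is introduced afterwards. Setting out from 3, heating with cyclohexene oxide (K2CO3, DMF, 110 °C) should open the epoxide anti to give rac-trans-2-(2,4-dibromo-6-methoxyphenoxy)cyclohexan-1-ol F1. Oxidation of the secondary alcohol with Dess–Martin periodinane (CH2Cl2, rt) comes back to the route at 7.

**Step 2.**
- What may go wrong: attack at the carbon para to the methoxy group instead of ortho to the OH, or a third bromination.
- Fallback: the order of the two C–Br bond formations is inverted, so that the contested second bromination falls on the carbon para to the OH, where the hydroxyl preference is strongest. Setting out from 1, ortho-selective bromination with Br2 and t-BuNH2 (toluene, −78 °C) should give 2-bromo-6-methoxyphenol F2. NBS in MeCN then brominates para to the OH and comes back to the route at 3.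

## Further compounds

F0 | step 5 | none | none
F1 | step 4 | rac-trans-2-(2,4-dibromo-6-methoxyphenoxy)cyclohexan-1-ol, (1R,2R) enantiomer drawn | COc1cc(Br)cc(Br)c1O[C@@H]1CCCC[C@H]1O
F2 | step 2 | 2-bromo-6-methoxyphenol | COc1cccc(Br)c1O
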